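The pyran of the ring A chroman is cut at O1–C2 and C3–C4. Atoms O1, C8a, C4a and C4 then form an ortho-quinone methide, while C2 with its two methyl groups and C3 are isobutene. One hetero-Diels–Alder reaction late in the route therefore closes the pyran ring and forms both bonds without touching either stereocentre. The cycloaddition precursor is a 2-(acetoxymethyl)phenol whose para position carries the complete chain: the (S)-carbinol as a silyl ether, the ketone, and the (S)-dihydrobenzofuran of ring B with its phenol capped as a methoxymethyl ether. It is assembled from a ring A Weinreb amide and a ring B aryllithium.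

Key step: step 14

Remark on the chemistry: both stereocentres of the target are (S); the carbinol is carried as a tert-butyldiphenylsilyl ether, which should survive the aqueous acid of step 12 better than a tert-butyldimethylsilyl ether, and the tertiary alcohol is left free throughout.

**Ring A fragment**

Step 1
Reactants: 1 5-bromo-2-hydroxybenzyl alcohol
Product: 2 6-bromo-2,2-dimethyl-4H-1,3-benzodioxine
Conditions: 2,2-dimethoxypropane, p-TsOH·H2O (cat.), acetone, rt
Reagents that add atoms: 2,2-dimethoxypropane, COC(C)(C)OC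
Why: Acid-catalysed transketalisation ties the phenol and the benzylic alcohol into one isopropylidene ketal that tolerates the organolithium and enolate steps that follow.

Step 2
Reactants: 2 6-bromo-2,2-dimethyl-4H-1,3-benzodioxine
Product: 4 methyl 2,2-dimethyl-4H-1,3-benzodioxine-6-carboxylate, via aryllithium 3 (not isolated)
Conditions: n-BuLi, THF, −78 °C; then cannulated into ClCO2Me (3 equiv), THF, −78 °C
Reagents that add atoms: methyl chloroformate, COC(=O)Cl
Why: Bromine–lithium exchange followed by inverse-addition acylation with excess chloroformate should give the aryl ester and keep double addition low.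

Step 3
Reactants: 4 methyl 2,2-dimethyl-4H-1,3-benzodioxine-6-carboxylate; 5 N-methoxy-N-methylacetamide
Product: 7 3-(2,2-dimethyl-4H-1,3-benzodioxin-6-yl)-N-methoxy-N-methyl-3-oxopropanamide, via lithium amide enolate 6 (not isolated)
Conditions: LiN(i-Pr)2 (2.2 equiv), 5 (2.2 equiv), THF, −78 °C; then 4, −78 to −20 °C; then H2O
Reagents that add atoms: none
Why: Crossed Claisen condensation of a fully preformed amide enolate with a non-enolisable aryl ester, driven by deprotonation of the β-keto amide by the second equivalent of enolate.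

Step 4
Reactants: 7 3-(2,2-dimethyl-4H-1,3-benzodioxin-6-yl)-N-methoxy-N-methyl-3-oxopropanamide
Product: 8 (3S)-3-(2,2-dimethyl-4H-1,3-benzodioxin-6-yl)-3-hydroxy-N-methoxy-N-methylpropanamide
Conditions: RuCl[(S,S)-TsDPEN](p-cymene) (1 mol%), HCO2H/Et3N (1:1), DMF, 30 °C
Reagents that add atoms: none
Why: Noyori–Ikariya asymmetric transfer hydrogenation, in which the (S,S) catalyst should deliver hydride to the aryl ketone in the same sense as for acetophenone and so give the (S)-benzylic alcohol (aryl outranks the CH2C(=O)N arm), while the near-neutral formate medium should spare the ketal.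

Step 5
Reactants: 8 (3S)-3-(2,2-dimethyl-4H-1,3-benzodioxin-6-yl)-3-hydroxy-N-methoxy-N-methylpropanamide
Product: 9 (3S)-3-[(tert-butyldiphenylsilyl)oxy]-3-(2,2-dimethyl-4H-1,3-benzodioxin-6-yl)-N-methoxy-N-methylpropanamide
Conditions: TBDPSCl, imidazole, DMAP (cat.), DMF, rt to 40 °C
Reagents that add atoms: tert-butyl(chloro)diphenylsilane, CC(C)(C)[Si](Cl)(c1ccccc1)c1ccccc1
Why: Standard silylation of a secondary alcohol gives an ether that blocks retro-aldol and dehydration pathways and is stable to organolithiums and to aqueous acetic acid.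

**Ring B fragment**

Step 6
Reactants: 10 4,6-dibromoresorcinol
Product: 11 1,5-dibromo-2,4-bis(prop-2-en-1-yloxy)benzene
Conditions: allyl bromide (2.5 equiv), K2CO3, DMF, rt to 50 °C
Reagents that add atoms: allyl bromide, C=CCBr
Why: Williamson etherification installs allyl ethers, which tolerate bromine–lithium exchange at −78 °C and the basic epoxidation and can later be removed under basic conditions that trigger the furan ring closure.

Step 7
Reactants: 11 1,5-dibromo-2,4-bis(prop-2-en-1-yloxy)benzene; 12 prenyl bromide (1-bromo-3-methylbut-2-ene)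
Product: 14 1-bromo-5-(3-methylbut-2-en-1-yl)-2,4-bis(prop-2-en-1-yloxy)benzene, via aryllithium 13 (not isolated)
Conditions: n-BuLi (1.0 equiv), THF, −78 °C; then 12, −78 °C to rt
Reagents that add atoms: none
Why: Mono bromine–lithium exchange of the symmetric dibromide (either bromine gives the same anion) followed by SN2 alkylation at the primary carbon of the allylic bromide should give the linear prenyl arene.

Step 8
Reactants: 14 1-bromo-5-(3-methylbut-2-en-1-yl)-2,4-bis(prop-2-en-1-yloxy)benzene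
Product: 15 (2R)-2-{[5-bromo-2,4-bis(prop-2-en-1-yloxy)phenyl]methyl}-3,3-dimethyloxirane
Conditions: D-fructose-derived Shi ketone (1,2:4,5-di-O-isopropylidene-β-D-erythro-2,3-hexodiulo-2,6-pyranose, 30 mol%), KHSO5 (Oxone), K2CO3, n-Bu4NHSO4, MeCN/CH2(OMe)2, aq. Na2B4O7/Na2EDTA buffer (pH 10.5), 0 °C
Reagents that add atoms: potassium peroxymonosulfate, [K+].[O-]S(=O)(=O)OO
Why: Shi asymmetric epoxidation, in which the chiral dioxirane should attack the trisubstituted alkene through the spiro transition state on the face that gives the (R)-epoxide, while the monosubstituted allyl ether alkenes react far more slowly.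

Step 9
Reactants: 15 (2R)-2-{[5-bromo-2,4-bis(prop-2-en-1-yloxy)phenyl]methyl}-3,3-dimethyloxirane
Product: 17 (2S)-5-bromo-2-(2-hydroxypropan-2-yl)-2,3-dihydro-1-benzofuran-6-ol, via epoxy resorcinol 16 (not isolated)
Conditions: Pd(PPh3)4 (5 mol%), K2CO3, MeOH, rt to 45 °C
Reagents that add atoms: none
Why: Tsuji–Trost deallylation by zerovalent palladium (methanol as allyl acceptor) frees both phenoxides, and the one next to the side chain opens the epoxide at its secondary carbon in a 5-exo-tet SN2 step with inversion, so the (R)-epoxide carbon becomes the (S)-C2 of the dihydrobenzofuran.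

Step 10
Reactants: 17 (2S)-5-bromo-2-(2-hydroxypropan-2-yl)-2,3-dihydro-1-benzofuran-6-ol
Product: 18 2-[(2S)-5-bromo-6-(methoxymethoxy)-2,3-dihydro-1-benzofuran-2-yl]propan-2-ol
Conditions: MOMCl, K2CO3, acetone, 0 °C to rt
Reagents that add atoms: chloromethyl methyl ether, COCCl
Why: Williamson-type O-alkylation of the phenoxide, with the tertiary alcohol left untouched because carbonate does not deprotonate it.

**Union, key step and endgame**

Step 11
Reactants: 18 2-[(2S)-5-bromo-6-(methoxymethoxy)-2,3-dihydro-1-benzofuran-2-yl]propan-2-ol (1.3 equiv); 9 (3S)-3-[(tert-butyldiphenylsilyl)oxy]-3-(2,2-dimethyl-4H-1,3-benzodioxin-6-yl)-N-methoxy-N-methylpropanamide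
Product: 20 (3S)-3-[(tert-butyldiphenylsilyl)oxy]-3-(2,2-dimethyl-4H-1,3-benzodioxin-6-yl)-1-[(2S)-2-(2-hydroxypropan-2-yl)-6-(methoxymethoxy)-2,3-dihydro-1-benzofuran-5-yl]propan-1-one, via dilithiated aryl alkoxide 19 (not isolated)
Conditions: 18, MeLi (1.0 equiv), THF, −78 °C; t-BuLi (2.0 equiv), −78 °C; then 9, −78 to −30 °C; then H2O
Reagents that add atoms: none
Why: Weinreb ketone synthesis, in which the alkoxide is formed first, bromine–lithium exchange then gives an aryllithium stabilised by the ortho methoxymethoxy group, and this adds only once because the chelated tetrahedral intermediate persists until the quench.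

Step 12
Reactants: 20 (3S)-3-[(tert-butyldiphenylsilyl)oxy]-3-(2,2-dimethyl-4H-1,3-benzodioxin-6-yl)-1-[(2S)-2-(2-hydroxypropan-2-yl)-6-(methoxymethoxy)-2,3-dihydro-1-benzofuran-5-yl]propan-1-one
Product: 21 (3S)-3-[(tert-butyldiphenylsilyl)oxy]-3-[4-hydroxy-3-(hydroxymethyl)phenyl]-1-[(2S)-2-(2-hydroxypropan-2-yl)-6-(methoxymethoxy)-2,3-dihydro-1-benzofuran-5-yl]propan-1-one
Conditions: AcOH/THF/H2O (3:1:1), 40 °C
Reagents that add atoms: none
Why: Acid-catalysed ketal hydrolysis, which should be selective because an isopropylidene ketal hydrolyses far faster than the formaldehyde-derived methoxymethyl acetal and the tert-butyldiphenylsilyl ether is stable to aqueous acetic acid.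

Step 13
Reactants: 21 (3S)-3-[(tert-butyldiphenylsilyl)oxy]-3-[4-hydroxy-3-(hydroxymethyl)phenyl]-1-[(2S)-2-(2-hydroxypropan-2-yl)-6-(methoxymethoxy)-2,3-dihydro-1-benzofuran-5-yl]propan-1-one
Product: 22 {5-[(1S)-1-[(tert-butyldiphenylsilyl)oxy]-3-[(2S)-2-(2-hydroxypropan-2-yl)-6-(methoxymethoxy)-2,3-dihydro-1-benzofuran-5-yl]-3-oxopropyl]-2-hydroxyphenyl}methyl acetate
Conditions: Novozym 435 (immobilised Candida antarctica lipase B), vinyl acetate, t-BuOMe/THF, 35 °C
Reagents that add atoms: vinyl acetate, CC(=O)OC=C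
Why: Lipase-catalysed transesterification acylates primary aliphatic alcohols but not phenols or tertiary alcohols, so only the benzylic CH2OH should be acetylated, and tautomerisation of the released enol to acetaldehyde makes the transfer irreversible.

Step 14
Reactants: 22 {5-[(1S)-1-[(tert-butyldiphenylsilyl)oxy]-3-[(2S)-2-(2-hydroxypropan-2-yl)-6-(methoxymethoxy)-2,3-dihydro-1-benzofuran-5-yl]-3-oxopropyl]-2-hydroxyphenyl}methyl acetate; 23 isobutene
Product: 25 (3S)-3-[(tert-butyldiphenylsilyl)oxy]-3-(2,2-dimethyl-3,4-dihydro-2H-chromen-6-yl)-1-[(2S)-2-(2-hydroxypropan-2-yl)-6-(methoxymethoxy)-2,3-dihydro-1-benzofuran-5-yl]propan-1-one, via ortho-quinone methide 24 (not isolated)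
Conditions: isobutene (liquefied, large excess)/PhMe, i-Pr2NEt (1.5 equiv), sealed steel pressure vessel, 90 °C
Reagents that add atoms: none
Why: The amine assists 1,4-elimination of acetic acid from the ortho-hydroxybenzyl acetate to give ortho-quinone methide 24, whose O1=C8a–C4a=C4 unit is an electron-poor 1-oxadiene that adds isobutene in an inverse-electron-demand hetero-Diels–Alder reaction. The closest known reaction type is the trapping of thermally or base-generated ortho-quinone methides by 1,1-disubstituted alkenes to give 2,2-disubstituted chromans. The pyran ring is closed by an intermolecular [4+2] cycloaddition that forms C4–C3 and O1–C2 in one concerted, asynchronous event and restores the aromaticity of ring A. No stereocentre is created, because C2 carries two identical methyl groups, and the two (S) centres are remote from the reacting atoms. The step needs regioselectivity, secured by the polarised transition state in which the methide carbon C4 bonds to the CH2 terminus while positive charge builds on the tertiary carbon that ends on oxygen, and chemoselectivity, secured by acetate being a far better leaving group than the para silyloxy group (no para-quinone methide), by the capped ring B phenol, and by the large excess of isobutene at high dilution, which should outrun oligomerisation of 24.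

Step 15
Reactants: 25 (3S)-3-[(tert-butyldiphenylsilyl)oxy]-3-(2,2-dimethyl-3,4-dihydro-2H-chromen-6-yl)-1-[(2S)-2-(2-hydroxypropan-2-yl)-6-(methoxymethoxy)-2,3-dihydro-1-benzofuran-5-yl]propan-1-one
Product: 26 (3S)-3-[(tert-butyldiphenylsilyl)oxy]-3-(2,2-dimethyl-3,4-dihydro-2H-chromen-6-yl)-1-[(2S)-6-hydroxy-2-(2-hydroxypropan-2-yl)-2,3-dihydro-1-benzofuran-5-yl]propan-1-one
Conditions: MgBr2·OEt2 (4 equiv), Et2O/CH2Cl2, 0 °C to rt
Reagents that add atoms: none
Why: Chelation-assisted acetal cleavage, in which magnesium bound between the ketone oxygen and the ortho methoxymethyl oxygen activates this one acetal for bromide attack and should leave the silyl ether and both cyclic ethers untouched.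

Step 16
Reactants: 26 (3S)-3-[(tert-butyldiphenylsilyl)oxy]-3-(2,2-dimethyl-3,4-dihydro-2H-chromen-6-yl)-1-[(2S)-6-hydroxy-2-(2-hydroxypropan-2-yl)-2,3-dihydro-1-benzofuran-5-yl]propan-1-one
Product: 27 (3S)-3-(2,2-dimethyl-3,4-dihydro-2H-chromen-6-yl)-3-hydroxy-1-[(2S)-6-hydroxy-2-(2-hydroxypropan-2-yl)-2,3-dihydro-1-benzofuran-5-yl]propan-1-one
Conditions: Bu4NF/AcOH (1:1, 5 equiv), THF, rt to 40 °C
Reagents that add atoms: none
Why: Fluoride-mediated desilylation buffered with acetic acid keeps the medium non-basic, so β-elimination or retro-aldol cleavage of the liberated β-hydroxy ketone should not compete.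

**Compound list**

1 | 5-bromo-2-hydroxybenzyl alcohol | OCc1cc(Br)ccc1O | starting material
2 | 6-bromo-2,2-dimethyl-4H-1,3-benzodioxine | CC1(C)OCc2cc(Br)ccc2O1 | intermediate
3 | (2,2-dimethyl-4H-1,3-benzodioxin-6-yl)lithium (not isolated) | [Li]c1ccc2OC(C)(C)OCc2c1 | intermediate
4 | methyl 2,2-dimethyl-4H-1,3-benzodioxine-6-carboxylate | COC(=O)c1ccc2OC(C)(C)OCc2c1 | intermediate
5 | N-methoxy-N-methylacetamide | CC(=O)N(C)OC | starting material
6 | lithium 1-[methoxy(methyl)amino]ethen-1-olate (not isolated) | C=C(O[Li])N(C)OC | intermediate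
7 | 3-(2,2-dimethyl-4H-1,3-benzodioxin-6-yl)-N-methoxy-N-methyl-3-oxopropanamide | CON(C)C(=O)CC(=O)c1ccc2OC(C)(C)OCc2c1 | intermediate
8 | (3S)-3-(2,2-dimethyl-4H-1,3-benzodioxin-6-yl)-3-hydroxy-N-methoxy-N-methylpropanamide | CC1(C)OCc2cc([C@@H](O)CC(=O)N(C)OC)ccc2O1 | intermediate
9 | (3S)-3-[(tert-butyldiphenylsilyl)oxy]-3-(2,2-dimethyl-4H-1,3-benzodioxin-6-yl)-N-methoxy-N-methylpropanamide | CC1(C)OCc2cc([C@@H](O[Si](c3ccccc3)(c3ccccc3)C(C)(C)C)CC(=O)N(C)OC)ccc2O1 | intermediate
10 | 4,6-dibromoresorcinol (4,6-dibromobenzene-1,3-diol) | Oc1cc(O)c(Br)cc1Br | starting material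
11 | 1,5-dibromo-2,4-bis(prop-2-en-1-yloxy)benzene | C=CCOc1cc(OCC=C)c(Br)cc1Br | intermediate
12 | prenyl bromide (1-bromo-3-methylbut-2-ene) | CC(C)=CCBr | starting material
13 | [5-bromo-2,4-bis(prop-2-en-1-yloxy)phenyl]lithium (not isolated) | [Li]c1cc(Br)c(OCC=C)cc1OCC=C | intermediate
14 | 1-bromo-5-(3-methylbut-2-en-1-yl)-2,4-bis(prop-2-en-1-yloxy)benzene | C=CCOc1cc(OCC=C)c(CC=C(C)C)cc1Br | intermediate
15 | (2R)-2-{[5-bromo-2,4-bis(prop-2-en-1-yloxy)phenyl]methyl}-3,3-dimethyloxirane | C=CCOc1cc(OCC=C)c(C[C@H]2OC2(C)C)cc1Br | intermediate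
16 | 4-bromo-6-{[(2R)-3,3-dimethyloxiran-2-yl]methyl}benzene-1,3-diol (not isolated) | Oc1cc(O)c(C[C@H]2OC2(C)C)cc1Br | intermediate
17 | (2S)-5-bromo-2-(2-hydroxypropan-2-yl)-2,3-dihydro-1-benzofuran-6-ol | Oc1cc2O[C@H](C(C)(C)O)Cc2cc1Br | intermediate
18 | 2-[(2S)-5-bromo-6-(methoxymethoxy)-2,3-dihydro-1-benzofuran-2-yl]propan-2-ol | COCOc1cc2O[C@H](C(C)(C)O)Cc2cc1Br | intermediate
19 | lithium 2-[(2S)-5-lithio-6-(methoxymethoxy)-2,3-dihydro-1-benzofuran-2-yl]propan-2-olate (not isolated) | COCOc1cc2O[C@H](C(C)(C)O[Li])Cc2cc1[Li] | intermediate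
20 | (3S)-3-[(tert-butyldiphenylsilyl)oxy]-3-(2,2-dimethyl-4H-1,3-benzodioxin-6-yl)-1-[(2S)-2-(2-hydroxypropan-2-yl)-6-(methoxymethoxy)-2,3-dihydro-1-benzofuran-5-yl]propan-1-one | CC1(C)OCc2cc([C@@H](O[Si](c3ccccc3)(c3ccccc3)C(C)(C)C)CC(=O)c3cc4c(cc3OCOC)O[C@H](C(C)(C)O)C4)ccc2O1 | intermediate
21 | (3S)-3-[(tert-butyldiphenylsilyl)oxy]-3-[4-hydroxy-3-(hydroxymethyl)phenyl]-1-[(2S)-2-(2-hydroxypropan-2-yl)-6-(methoxymethoxy)-2,3-dihydro-1-benzofuran-5-yl]propan-1-one | OCc1cc([C@@H](O[Si](c2ccccc2)(c2ccccc2)C(C)(C)C)CC(=O)c2cc3c(cc2OCOC)O[C@H](C(C)(C)O)C3)ccc1O | intermediate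
22 | {5-[(1S)-1-[(tert-butyldiphenylsilyl)oxy]-3-[(2S)-2-(2-hydroxypropan-2-yl)-6-(methoxymethoxy)-2,3-dihydro-1-benzofuran-5-yl]-3-oxopropyl]-2-hydroxyphenyl}methyl acetate | CC(=O)OCc1cc([C@@H](O[Si](c2ccccc2)(c2ccccc2)C(C)(C)C)CC(=O)c2cc3c(cc2OCOC)O[C@H](C(C)(C)O)C3)ccc1O | intermediate
23 | isobutene (2-methylpropene) | CC(C)=C | starting material
24 | 4-{(1S)-1-[(tert-butyldiphenylsilyl)oxy]-3-[(2S)-2-(2-hydroxypropan-2-yl)-6-(methoxymethoxy)-2,3-dihydro-1-benzofuran-5-yl]-3-oxopropyl}-6-methylidenecyclohexa-2,4-dien-1-one (not isolated) | C=C1C=C([C@@H](O[Si](c2ccccc2)(c2ccccc2)C(C)(C)C)CC(=O)c2cc3c(cc2OCOC)O[C@H](C(C)(C)O)C3)C=CC1=O | intermediate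
25 | (3S)-3-[(tert-butyldiphenylsilyl)oxy]-3-(2,2-dimethyl-3,4-dihydro-2H-chromen-6-yl)-1-[(2S)-2-(2-hydroxypropan-2-yl)-6-(methoxymethoxy)-2,3-dihydro-1-benzofuran-5-yl]propan-1-one | CC1(C)CCc2cc([C@@H](O[Si](c3ccccc3)(c3ccccc3)C(C)(C)C)CC(=O)c3cc4c(cc3OCOC)O[C@H](C(C)(C)O)C4)ccc2O1 | intermediate
26 | (3S)-3-[(tert-butyldiphenylsilyl)oxy]-3-(2,2-dimethyl-3,4-dihydro-2H-chromen-6-yl)-1-[(2S)-6-hydroxy-2-(2-hydroxypropan-2-yl)-2,3-dihydro-1-benzofuran-5-yl]propan-1-one | CC1(C)CCc2cc([C@@H](O[Si](c3ccccc3)(c3ccccc3)C(C)(C)C)CC(=O)c3cc4c(cc3O)O[C@H](C(C)(C)O)C4)ccc2O1 | intermediate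
27 | (3S)-3-(2,2-dimethyl-3,4-dihydro-2H-chromen-6-yl)-3-hydroxy-1-[(2S)-6-hydroxy-2-(2-hydroxypropan-2-yl)-2,3-dihydro-1-benzofuran-5-yl]propan-1-one | CC1(C)CCc2cc([C@@H](O)CC(=O)c3cc4c(cc3O)O[C@H](C(C)(C)O)C4)ccc2O1 | target

**Step count**

Total: 16 steps. Longest linear sequence: 11 steps (steps 1–5 or 6–10, then 11–16).

**Steps most likely to fail**

1. Step 14. The transient methide may oligomerise or be captured by oxygen nucleophiles faster than the unactivated alkene adds, and the amine at 90 °C may induce β-elimination of the silyloxy group next to the ketone. The fallback closes the pyran before the chain is built, where forcing conditions are tolerated. Setting out from ester 4, the ketal would be hydrolysed (AcOH/H2O, 70 °C) to methyl 4-hydroxy-3-(hydroxymethyl)benzoate F1. Heating F1 with excess isobutene 23 at about 170 °C in an autoclave should dehydrate it to methyl 3-methylidene-4-oxocyclohexa-1,5-diene-1-carboxylate F2 (not isolated), which the alkene traps to give methyl 2,2-dimethyl-3,4-dihydro-2H-chromene-6-carboxylate F3. Claisen condensation with enolate 6 as in step 3 would give 3-(2,2-dimethyl-3,4-dihydro-2H-chromen-6-yl)-N-methoxy-N-methyl-3-oxopropanamide F4. Transfer hydrogenation as in step 4 would give (3S)-3-(2,2-dimethyl-3,4-dihydro-2H-chromen-6-yl)-3-hydroxy-N-methoxy-N-methylpropanamide F5, and silylation as in step 5 its tert-butyldiphenylsilyl ether F6. Addition of 19 as in step 11 returns to the route at 25.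

2. Step 13. Acyl transfer may stall because the enzyme does not accept the bulky substrate. The fallback activates the hydroxyl group and not the acyl donor: Mitsunobu esterification of 21 with AcOH (PPh3, DIAD, THF, 0 °C). Acetic acid, far more acidic than the phenol, is the preferred pronucleophile for the activated primary benzylic alcohol. If the activated alcohol collapses to methide 24, acetic acid adds back at the methide carbon to give the same product. The fallback leaves 21 and arrives at 22 and makes no new compound (F0).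

3. Step 12. Hydrolysis may not stop at the ketal, and the methoxymethyl ether activated by the neighbouring ketone may be lost as well. The fallback removes both acetals on purpose and runs the cycloaddition with the ring B phenol free but hydrogen-bonded to the ketone. From 20, 1 M HCl in THF at rt should give (3S)-3-[(tert-butyldiphenylsilyl)oxy]-1-[(2S)-6-hydroxy-2-(2-hydroxypropan-2-yl)-2,3-dihydro-1-benzofuran-5-yl]-3-[4-hydroxy-3-(hydroxymethyl)phenyl]propan-1-one F7. Lipase acetylation as in step 13 would give its benzylic monoacetate F8. Elimination and cycloaddition as in step 14, through the ortho-quinone methide with free ring B phenol F9 (not isolated), would rejoin the route at 26 and make step 15 unnecessary.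

**Further compounds**

F1 | step 14 | methyl 4-hydroxy-3-(hydroxymethyl)benzoate | COC(=O)c1ccc(O)c(CO)c1
F2 | step 14 | methyl 3-methylidene-4-oxocyclohexa-1,5-diene-1-carboxylate (not isolated) | COC(=O)C1=CC(=C)C(=O)C=C1
F3 | step 14 | methyl 2,2-dimethyl-3,4-dihydro-2H-chromene-6-carboxylate | COC(=O)c1ccc2OC(C)(C)CCc2c1
F4 | step 14 | 3-(2,2-dimethyl-3,4-dihydro-2H-chromen-6-yl)-N-methoxy-N-methyl-3-oxopropanamide | CON(C)C(=O)CC(=O)c1ccc2OC(C)(C)CCc2c1
F5 | step 14 | (3S)-3-(2,2-dimethyl-3,4-dihydro-2H-chromen-6-yl)-3-hydroxy-N-methoxy-N-methylpropanamide | CC1(C)CCc2cc([C@@H](O)CC(=O)N(C)OC)ccc2O1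
F6 | step 14 | (3S)-3-[(tert-butyldiphenylsilyl)oxy]-3-(2,2-dimethyl-3,4-dihydro-2H-chromen-6-yl)-N-methoxy-N-methylpropanamide | CC1(C)CCc2cc([C@@H](O[Si](c3ccccc3)(c3ccccc3)C(C)(C)C)CC(=O)N(C)OC)ccc2O1
F0 | step 13 | none | none
F7 | step 12 | (3S)-3-[(tert-butyldiphenylsilyl)oxy]-1-[(2S)-6-hydroxy-2-(2-hydroxypropan-2-yl)-2,3-dihydro-1-benzofuran-5-yl]-3-[4-hydroxy-3-(hydroxymethyl)phenyl]propan-1-one | OCc1cc([C@@H](O[Si](c2ccccc2)(c2ccccc2)C(C)(C)C)CC(=O)c2cc3c(cc2O)O[C@H](C(C)(C)O)C3)ccc1O
F8 | step 12 | {5-[(1S)-1-[(tert-butyldiphenylsilyl)oxy]-3-[(2S)-6-hydroxy-2-(2-hydroxypropan-2-yl)-2,3-dihydro-1-benzofuran-5-yl]-3-oxopropyl]-2-hydroxyphenyl}methyl acetate | CC(=O)OCc1cc([C@@H](O[Si](c2ccccc2)(c2ccccc2)C(C)(C)C)CC(=O)c2cc3c(cc2O)O[C@H](C(C)(C)O)C3)ccc1O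
F9 | step 12 | 4-{(1S)-1-[(tert-butyldiphenylsilyl)oxy]-3-[(2S)-6-hydroxy-2-(2-hydroxypropan-2-yl)-2,3-dihydro-1-benzofuran-5-yl]-3-oxopropyl}-6-methylidenecyclohexa-2,4-dien-1-one (not isolated) | C=C1C=C([C@@H](O[Si](c2ccccc2)(c2ccccc2)C(C)(C)C)CC(=O)c2cc3c(cc2O)O[C@H](C(C)(C)O)C3)C=CC1=O
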